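**Retrosynthetic overview**
1. Target ⇐ acetylation, C18 ester demethylation and chemoselective reduction of a C15 acid / C18 methyl ester (pinifolic acid 18-methyl ester).
2. C12–C13 bond ⇐ SN2 (inversion) opening of bought (S)-β-butyrolactone by a C12 organomagnesium/copper reagent; this sets C13.
3. C12 bromide ⇐ excision of the isobutyryl end of a 13-isopropyl ketone (enolate hydroxylation, periodate cleavage, reduction, bromination).
4. Exocyclic C8=C17 ⇐ key step: [1,5]-sigmatropic hydrogen shift (retro-ene, loss of N2) of the allylic diazene made from the C7=C8–CHO enal.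
5. Keto-enal ⇐ oxidative opening of ring C (C13=C14) of methyl abietate. No ring is formed anywhere: rings A and B, with C4, C5, C9 and C10, are bought intact.

Assumption: methyl abietate (CAS 127-25-3) and (S)-β-butyrolactone are bought as such; carbons are numbered as in abietane for 1–6 and as in labdane from 7 on (abietane C14 = labdane C17).

**Route**

Step 1
Reactants: 1 methyl abietate
Product: 3 methyl 13-oxo-13,14-secoabiet-7-en-14-al-18-oate, via 13,14-diol 2 (not isolated)
Conditions: OsO4 (2 mol%), NMO (1.1 eq), acetone–H2O, rt; then NaIO4, rt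
Reagents that add atoms: OsO4 (O=[Os](=O)(=O)=O); N-methylmorpholine N-oxide (C[N+]1([O-])CCOCC1); water (O)
Why: Upjohn dihydroxylation takes the more exposed, more electron-rich C13=C14 bond of the diene, and Malaprade cleavage of the cis-diol opens ring C to an enal (too electron-poor to react on) and an isopropyl ketone, with no stereocentre touched.

Step 2
Reactants: 3 methyl 13-oxo-13,14-secoabiet-7-en-14-al-18-oate
Product: 7 methyl 13-oxo-13,14-secoabiet-8(14)-en-18-oate, via tosylhydrazone 4 (not isolated), via allylic tosylhydrazine 5 (not isolated), via allylic diazene 6 (not isolated)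
Conditions: TsNHNH2 (1.05 eq), THF, 4 Å MS, rt; then catecholborane, 0 °C; then NaOAc·3H2O, 65 °C
Reagents that add atoms: none
Why: Aldehyde-selective hydrazone formation, Kabalka 1,2-reduction and acetate-induced loss of sulfinate give the allylic diazene, whose [1,5]-sigmatropic hydrogen shift with loss of N2 (allylic diazene rearrangement) delivers H to C7 and moves the double bond out of the ring to C8=C17 under kinetic control; the hindered ketone is left alone at 0 °C and no stereocentre is formed.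

Step 3
Reactants: 7 methyl 13-oxo-13,14-secoabiet-8(14)-en-18-oate
Product: 9 methyl 12-hydroxy-13-oxo-13,14-secoabiet-8(14)-en-18-oate, via potassium enolate 8 (not isolated)
Conditions: KN(SiMe3)2, THF, −78 °C; then 2-(phenylsulfonyl)-3-phenyloxaziridine, −78 °C; aq. NH4Cl
Reagents that add atoms: 2-(phenylsulfonyl)-3-phenyloxaziridine (O=S(=O)(N1OC1c1ccccc1)c1ccccc1)
Why: The bulky amide deprotonates kinetically at the C12 methylene and not at the isopropyl methine, and the enolate is hydroxylated by the racemic Davis oxaziridine (enolate oxidation); the new C12 centre is a mixture that is erased in step 4.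

Step 4
Reactants: 9 methyl 12-hydroxy-13-oxo-13,14-secoabiet-8(14)-en-18-oate
Product: 11 methyl 12-hydroxy-13,14,15,16-tetranorlabd-8(17)-en-18-oate, via aldehyde 10 (not isolated)
Conditions: NaIO4, THF–H2O (pH 7), rt; then NaBH4, 0 °C
Reagents that add atoms: none
Why: Malaprade cleavage of the α-ketol removes the isobutyryl unit as isobutyric acid and NaBH4 reduces the resulting aldehyde in the same flask, while the hindered ester and the 1,1-disubstituted alkene are inert to both reagents.

Step 5
Reactants: 11 methyl 12-hydroxy-13,14,15,16-tetranorlabd-8(17)-en-18-oate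
Product: 12 methyl 12-bromo-13,14,15,16-tetranorlabd-8(17)-en-18-oate
Conditions: CBr4, PPh3, CH2Cl2, 0 °C
Reagents that add atoms: carbon tetrabromide (BrC(Br)(Br)Br)
Why: Appel bromination of the unhindered primary alcohol runs under neutral conditions that do not isomerise the exocyclic alkene.

Step 6
Reactants: 12 methyl 12-bromo-13,14,15,16-tetranorlabd-8(17)-en-18-oate; 13 (S)-β-butyrolactone
Product: 15 (13S)-18-methoxy-18-oxolabd-8(17)-en-15-oic acid, via alkylmagnesium bromide 14 (not isolated)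
Conditions: Mg, THF, 35 °C; then CuBr·SMe2 (10 mol%), 13 (1.3 eq), THF–Me2S, −30 → 0 °C; cold 1 M HCl
Reagents that add atoms: none
Why: The primary organomagnesium reagent forms without attacking the neopentyl-type C18 ester and, under catalysis by monovalent copper, opens the β-lactone by SN2 attack at the β-carbon (alkyl–oxygen cleavage) with inversion, so the bought (S) centre becomes (13S) (same descriptor, because O is replaced by C) and the whole side chain arrives in one step.

Step 7
Reactants: 15 (13S)-18-methoxy-18-oxolabd-8(17)-en-15-oic acid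
Product: 17 methyl (13S)-15-hydroxylabd-8(17)-en-18-oate, via mixed carbonic anhydride 16 (not isolated)
Conditions: ClCO2Et, Et3N, THF, −10 °C; then NaBH4, H2O, 0 °C
Reagents that add atoms: none
Why: Mixed-anhydride activation followed by borohydride reduction converts only the free acid into the primary alcohol, leaving the methyl ester and the alkene untouched.

Step 8
Reactants: 17 methyl (13S)-15-hydroxylabd-8(17)-en-18-oate
Product: 18 (13S)-15-hydroxylabd-8(17)-en-18-oic acid
Conditions: n-PrSLi, HMPA, rt; then cold 1 M HCl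
Reagents that add atoms: none
Why: Thiolate SN2 demethylation at the ester methyl group (Bartlett–Johnson cleavage of hindered methyl esters) frees the C18 acid without the strongly basic or acidic conditions that could move the exocyclic alkene.

Step 9
Reactants: 18 (13S)-15-hydroxylabd-8(17)-en-18-oic acid
Product: 19 (13S)-15-acetoxylabd-8(17)-en-18-oic acid
Conditions: Ac2O, pyridine, DMAP (cat.), CH2Cl2, rt; aq. NaHCO3, then dilute HCl
Reagents that add atoms: acetic anhydride (CC(=O)OC(C)=O)
Why: Standard O-acylation of the primary alcohol, with any mixed anhydride at the hindered acid hydrolysed in the aqueous work-up.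

**Compound list**
1 | methyl abietate = methyl abieta-7,13-dien-18-oate (4R,5R,9R,10R; 4α-CO2CH3, 4β-CH3, 5α-H, 9α-H, 10β-CH3) | CC(C)C1=CC2=CC[C@@H]3[C@](C)(CCC[C@@]3(C)C(=O)OC)[C@H]2CC1 | starting material
2 | methyl 13,14-dihydroxyabiet-7-en-18-oate (cis-diol in ring C; C13/C14 configuration not assigned, both centres vanish in the same flask; not isolated) | OC1C2=CC[C@@H]3[C@](C)(CCC[C@@]3(C)C(=O)OC)[C@H]2CCC1(O)C(C)C | intermediate
3 | methyl 13-oxo-13,14-secoabiet-7-en-14-al-18-oate (ring C opened: CHO on C8 of the C7=C8 alkene, CH2CH2C(=O)CH(CH3)2 on C9, 9α-H) | O=CC1=CC[C@@H]2[C@](C)(CCC[C@@]2(C)C(=O)OC)[C@H]1CCC(=O)C(C)C | intermediate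
4 | (E)-p-toluenesulfonylhydrazone of the aldehyde of 3 (not isolated) | Cc1ccc(cc1)S(=O)(=O)N/N=C/C1=CC[C@@H]2[C@](C)(CCC[C@@]2(C)C(=O)OC)[C@H]1CCC(=O)C(C)C | intermediate
5 | allylic N-tosylhydrazine from 1,2-reduction of 4 (TsNH–NH–CH2 on C8; boron-bound on nitrogen until hydrolysis; not isolated) | Cc1ccc(cc1)S(=O)(=O)NNCC1=CC[C@@H]2[C@](C)(CCC[C@@]2(C)C(=O)OC)[C@H]1CCC(=O)C(C)C | intermediate
6 | allylic diazene, HN=N–CH2 on C8 of the C7=C8 alkene (not isolated) | N=NCC1=CC[C@@H]2[C@](C)(CCC[C@@]2(C)C(=O)OC)[C@H]1CCC(=O)C(C)C | intermediate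
7 | methyl 13-oxo-13,14-secoabiet-8(14)-en-18-oate (labdane-type 8(17)-exocyclic methylene; 9β-CH2CH2C(=O)CH(CH3)2; decalin core 1R,4aR,5S,8aR) | C=C1CC[C@@H]2[C@](C)(CCC[C@@]2(C)C(=O)OC)[C@H]1CCC(=O)C(C)C | intermediate
8 | potassium enolate of 7 (C12=C13–OK, geometry immaterial; not isolated) | C=C1CC[C@@H]2[C@](C)(CCC[C@@]2(C)C(=O)OC)[C@H]1CC=C([O-])C(C)C.[K+] | intermediate
9 | methyl 12-hydroxy-13-oxo-13,14-secoabiet-8(14)-en-18-oate (both C12 epimers) | C=C1CC[C@@H]2[C@](C)(CCC[C@@]2(C)C(=O)OC)[C@H]1CC(O)C(=O)C(C)C | intermediate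
10 | methyl 12-oxo-13,14,15,16-tetranorlabd-8(17)-en-18-oate (CH2CHO on C9; not isolated) | C=C1CC[C@@H]2[C@](C)(CCC[C@@]2(C)C(=O)OC)[C@H]1CC=O | intermediate
11 | methyl 12-hydroxy-13,14,15,16-tetranorlabd-8(17)-en-18-oate | C=C1CC[C@@H]2[C@](C)(CCC[C@@]2(C)C(=O)OC)[C@H]1CCO | intermediate
12 | methyl 12-bromo-13,14,15,16-tetranorlabd-8(17)-en-18-oate | C=C1CC[C@@H]2[C@](C)(CCC[C@@]2(C)C(=O)OC)[C@H]1CCBr | intermediate
13 | (S)-β-butyrolactone = (4S)-4-methyloxetan-2-one | C[C@H]1CC(=O)O1 | starting material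
14 | alkylmagnesium bromide from 12 (C12–MgBr; not isolated) | C=C1CC[C@@H]2[C@](C)(CCC[C@@]2(C)C(=O)OC)[C@H]1CC[Mg]Br | intermediate
15 | (13S)-18-methoxy-18-oxolabd-8(17)-en-15-oic acid (18-methyl ester of pinifolic acid) | C=C1CC[C@@H]2[C@](C)(CCC[C@@]2(C)C(=O)OC)[C@H]1CC[C@H](C)CC(=O)O | intermediate
16 | ethyl carbonic mixed anhydride of 15 (not isolated) | C=C1CC[C@@H]2[C@](C)(CCC[C@@]2(C)C(=O)OC)[C@H]1CC[C@H](C)CC(=O)OC(=O)OCC | intermediate
17 | methyl (13S)-15-hydroxylabd-8(17)-en-18-oate | C=C1CC[C@@H]2[C@](C)(CCC[C@@]2(C)C(=O)OC)[C@H]1CC[C@H](C)CCO | intermediate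
18 | (13S)-15-hydroxylabd-8(17)-en-18-oic acid | C=C1CC[C@@H]2[C@](C)(CCC[C@@]2(C)C(=O)O)[C@H]1CC[C@H](C)CCO | intermediate
19 | (13S)-15-acetoxylabd-8(17)-en-18-oic acid = (1R,4aR,5S,8aR)-5-[(3S)-5-acetoxy-3-methylpentyl]-1,4a-dimethyl-6-methylidenedecahydronaphthalene-1-carboxylic acid (CNP0401865.1) | C=C1CC[C@@H]2[C@](C)(CCC[C@@]2(C)C(=O)O)[C@H]1CC[C@H](C)CCOC(C)=O | target

**Step count and risks**
Total steps: 9. Longest linear sequence: 9 (1 → 19; 13 is used as bought).

The three steps most likely to fail, in decreasing order of risk, are steps 6, 2 and 3.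

Step 6. An alkylmagnesium reagent must form next to an ester, even if a hindered one, and must then attack the β-carbon of the lactone and not its carbonyl. The fallback sets out from 12, still through 14, and replaces the lactone by a secondary tosylate that has no carbonyl group. Bought (S)-butane-1,3-diol is silylated at the primary hydroxyl (t-BuMe2SiCl, imidazole, CH2Cl2, −20 °C) to (S)-4-(tert-butyldimethylsilyloxy)butan-2-ol F1. Tosylation (TsCl, pyridine, 0 °C) gives (S)-4-(tert-butyldimethylsilyloxy)butan-2-yl p-toluenesulfonate F2. F2 is coupled with 14 under CuI/TMEDA/LiOMe catalysis (THF, 0 °C; SN2 with inversion, again giving 13S) to methyl (13S)-15-(tert-butyldimethylsilyloxy)labd-8(17)-en-18-oate F3. Bu4NF in THF then frees the alcohol, and the route is back at 17, with 15, 16 and step 7 bypassed.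

Step 2. The one-flask hydrazone reduction may also touch the side-chain ketone or stall before the diazene. The fallback sets out from 3 and reaches the same diazene from an alcohol. The aldehyde alone is reduced (NaBH4, CH2Cl2–MeOH, −78 °C) to methyl 14-hydroxy-13-oxo-13,14-secoabiet-7-en-18-oate F4. Mitsunobu coupling of F4 with 2-nitrobenzenesulfonylhydrazide (PPh3, diethyl azodicarboxylate, N-methylmorpholine, −30 °C) gives the N-allyl-N-(2-nitrophenylsulfonyl)hydrazine F5. On warming to rt, F5 loses the sulfinic acid to give allylic diazene 6, which rearranges as before, and the route is back at 7.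

Step 3. Kinetic enolisation or oxygen transfer to the hindered enolate may be unselective. The fallback sets out from 7 and degrades the isobutyryl group from its other side. Autoxidation (KOC(CH3)3, O2, t-BuOH–DME, 0 °C) passes through the tertiary 15-hydroperoxy ketone F6, which fragments to acetone and methyl hydrogen 14,15,16-trinorlabd-8(17)-ene-13,18-dioate (13-acid, 18-ester) F7. F7 is turned (N-hydroxypyridine-2-thione, DCC, DMAP cat., CH2Cl2, dark) into the Barton ester F8. Irradiation of F8 with CHI3 in benzene gives methyl 12-iodo-13,14,15,16-tetranorlabd-8(17)-en-18-oate F9. Iodine–lithium exchange (t-BuLi, 2.1 eq, Et2O, −78 °C) gives the C12 alkyllithium F10, and MgBr2·OEt2 converts it into 14, where the route is rejoined with steps 4 and 5 bypassed.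

**Further compounds**
F1 | step 6 | (S)-4-(tert-butyldimethylsilyloxy)butan-2-ol | C[C@H](O)CCO[Si](C)(C)C(C)(C)C
F2 | step 6 | (S)-4-(tert-butyldimethylsilyloxy)butan-2-yl p-toluenesulfonate | C[C@H](OS(=O)(=O)c1ccc(C)cc1)CCO[Si](C)(C)C(C)(C)C
F3 | step 6 | methyl (13S)-15-(tert-butyldimethylsilyloxy)labd-8(17)-en-18-oate | C=C1CC[C@@H]2[C@](C)(CCC[C@@]2(C)C(=O)OC)[C@H]1CC[C@H](C)CCO[Si](C)(C)C(C)(C)C
F4 | step 2 | methyl 14-hydroxy-13-oxo-13,14-secoabiet-7-en-18-oate | OCC1=CC[C@@H]2[C@](C)(CCC[C@@]2(C)C(=O)OC)[C@H]1CCC(=O)C(C)C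
F5 | step 2 | N-allyl-N-(2-nitrophenylsulfonyl)hydrazine derived from F4 (N on C14) | NN(CC1=CC[C@@H]2[C@](C)(CCC[C@@]2(C)C(=O)OC)[C@H]1CCC(=O)C(C)C)S(=O)(=O)c1ccccc1[N+](=O)[O-]
F6 | step 3 | methyl 15-hydroperoxy-13-oxo-13,14-secoabiet-8(14)-en-18-oate | C=C1CC[C@@H]2[C@](C)(CCC[C@@]2(C)C(=O)OC)[C@H]1CCC(=O)C(C)(C)OO
F7 | step 3 | methyl hydrogen 14,15,16-trinorlabd-8(17)-ene-13,18-dioate (13-acid, 18-methyl ester) | C=C1CC[C@@H]2[C@](C)(CCC[C@@]2(C)C(=O)OC)[C@H]1CCC(=O)O
F8 | step 3 | Barton ester of F7 (O-acyl N-hydroxypyridine-2-thione) | C=C1CC[C@@H]2[C@](C)(CCC[C@@]2(C)C(=O)OC)[C@H]1CCC(=O)ON1C=CC=CC1=S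
F9 | step 3 | methyl 12-iodo-13,14,15,16-tetranorlabd-8(17)-en-18-oate | C=C1CC[C@@H]2[C@](C)(CCC[C@@]2(C)C(=O)OC)[C@H]1CCI
F10 | step 3 | C12 alkyllithium from F9 | C=C1CC[C@@H]2[C@](C)(CCC[C@@]2(C)C(=O)OC)[C@H]1CC[Li]
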